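**Plan**
- Retrosynthesis: the aryl silyl ether and the C5–propenyl bond (back to a C5 bromide) are cut first. Next, O1–C2 and C3a–C3 of the dihydrofuran are cut together, giving an (E)-propenylarene and ring A as a cyclohexadienone ketal. Last, the alkene C=C is cut back to an aldehyde.
- Enabling feature: O1 and the C7 methoxy group sit on adjacent carbons of ring A (C7a, C7). Ring A can therefore be carried as a masked o-benzoquinone (C7a as C=O, C7 as C(OMe)2), whose ionisation makes the future C3a electrophilic. The 4-methoxy group of the C2 aryl ring stabilises a cation at C2.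
- Forward: silylation and Julia–Kocienski olefination give the alkene; oxidative dearomatisation of 4-bromo-2-methoxyphenol gives the dienone ketal. A chiral-acid-catalysed formal [3+2] annulation closes the dihydrofuran and re-aromatises ring A in one operation. Suzuki coupling at C5 and desilylation finish.
- Stereochemistry: C3 comes from catalyst-controlled face selection in the C–C bond formation; C2 from trans-selective cation capture relative to the C3 methyl. Both E-alkenes come from E-selective olefination and stereoretentive coupling.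

Key step: step 4

Assumption: the sense of induction of the chiral acid in step 4 cannot be predicted with confidence; the catalyst enantiomer that leads to the (2S,3S) series is assigned by a test run.

Step 1
Reactants: 1 3-hydroxy-4,5-dimethoxybenzaldehyde
Product: 2 3,4-dimethoxy-5-[(triisopropylsilyl)oxy]benzaldehyde
Conditions: TIPSCl (1.2 equiv), imidazole (2.5 equiv), DMF, rt
Reagents that add atoms: chlorotriisopropylsilane, CC(C)[Si](Cl)(C(C)C)C(C)C
Why: Imidazole-mediated O-silylation (silyl ether protection) masks the only free phenol, which would otherwise trap the cationic electrophile of step 4, and the hindered aryl TIPS ether should tolerate KHMDS, the acid of step 4 and the phosphate base of step 5.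

Step 2
Reactants: 2 3,4-dimethoxy-5-[(triisopropylsilyl)oxy]benzaldehyde
Product: 3 triisopropyl{2,3-dimethoxy-5-[(E)-prop-1-en-1-yl]phenoxy}silane
Conditions: 5-(ethylsulfonyl)-1-phenyl-1H-tetrazole (1.3 equiv), KHMDS (1.25 equiv), DME, −60 °C; then 2, −60 °C → rt
Reagents that add atoms: 5-(ethylsulfonyl)-1-phenyl-1H-tetrazole, CCS(=O)(=O)c1nnnn1-c1ccccc1
Why: Julia–Kocienski olefination: the potassium-metalated phenyltetrazolyl ethyl sulfone adds to the aldehyde, and Smiles rearrangement with loss of SO2 and the tetrazololate should give the conjugated alkene with the E selectivity usual for this sulfone type in DME, without touching the silyl ether.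

Step 3
Reactants: 4 4-bromo-2-methoxyphenol
Product: 5 4-bromo-6,6-dimethoxycyclohexa-2,4-dien-1-one
Conditions: PhI(OAc)2 (1.1 equiv), MeOH, 0 °C; NaHCO3 work-up, kept cold and used at once
Reagents that add atoms: methanol, CO
Why: Hypervalent-iodine oxidative dearomatisation of a 2-methoxyphenol in methanol (formation of a masked o-benzoquinone) adds methanol at the methoxy-bearing carbon to give the 6,6-dimethyl ketal, and the 4-bromo substituent should retard the Diels–Alder dimerisation typical of such dienones.

Step 4
Reactants: 3 triisopropyl{2,3-dimethoxy-5-[(E)-prop-1-en-1-yl]phenoxy}silane, 5 4-bromo-6,6-dimethoxycyclohexa-2,4-dien-1-one (1.3 equiv)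
Product: 7 {5-[(2S,3S)-5-bromo-7-methoxy-3-methyl-2,3-dihydro-1-benzofuran-2-yl]-2,3-dimethoxyphenoxy}triisopropylsilane, via oxocarbenium ion 6 (not isolated)
Conditions: IDPi (confined imidodiphosphorimidate Brønsted acid, 3 mol %, its enantiomer chosen for (2S,3S)-7), 5 Å MS, CH2Cl2/toluene, −78 → −50 °C; Et3N quench
Reagents that add atoms: none
Why: Proposed new method: the confined chiral acid protonates a ketal oxygen of 5 and expels methanol to give oxocarbenium ion 6 (an O-methylated o-quinone, i.e. the 4-bromo-2-methoxyphenoxonium ion) as a contact ion pair with the chiral anion; the methyl-bearing alkene carbon of 3 adds to the only unsubstituted electrophilic terminus of 6 (the CH next to C=O, the future C3a), the benzylic cation so formed (stabilised by the para-methoxy group) is captured by the dienone oxygen, and loss of the C3a proton re-aromatises ring A and returns the catalyst. The closest known reaction types are the Brønsted-acid-catalysed [3+2] coupling of para-quinone monoacetals with alkenes, the biomimetic acid-mediated condensation of quinone ketals with (E)-propenylbenzenes, and counter-anion-directed additions of simple alkenes to oxocarbenium ions catalysed by IDPi acids. The one ring that closes, the dihydrofuran, arises by intermolecular C–C bond formation followed by 5-exo-trig capture of the benzylic cation by oxygen (a stepwise formal [3+2] cycloaddition). C3 is set under catalyst control, the chiral anion selecting the alkene face that bonds to the planar cation, and C2 is set under substrate control, because ring closure (reversible under the acid through the stabilised cation) places the aryl group trans to the C3 methyl. The step needs attack at the ring CH rather than at the Br- or MeO-bearing termini, and ionisation rather than thermal Diels–Alder reaction or conjugate addition: only the CH adduct can aromatise, ipso adducts and carbon-trapped bicyclo[2.2.2]octenones can revert through the same cations to this thermodynamic sink, and the low temperature and the 4-bromo substituent disfavour the cycloaddition and dimerisation manifold of the dienone.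

Step 5
Reactants: 7 {5-[(2S,3S)-5-bromo-7-methoxy-3-methyl-2,3-dihydro-1-benzofuran-2-yl]-2,3-dimethoxyphenoxy}triisopropylsilane
Product: 8 {2,3-dimethoxy-5-[(2S,3S)-7-methoxy-3-methyl-5-[(E)-prop-1-en-1-yl]-2,3-dihydro-1-benzofuran-2-yl]phenoxy}triisopropylsilane
Conditions: (E)-propenyl-Bpin (1.5 equiv), Pd(dppf)Cl2 (5 mol %), K3PO4 (3 equiv), 1,4-dioxane/H2O, 70 °C
Reagents that add atoms: (E)-4,4,5,5-tetramethyl-2-(prop-1-en-1-yl)-1,3,2-dioxaborolane, C/C=C/B1OC(C)(C)C(C)(C)O1
Why: Suzuki–Miyaura coupling of the aryl bromide with an (E)-alkenylboronate should proceed with retention of alkene geometry, and the mild phosphate base should leave the C2 benzylic ether, the C3 stereocentre and the silyl ether intact.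

Step 6
Reactants: 8 {2,3-dimethoxy-5-[(2S,3S)-7-methoxy-3-methyl-5-[(E)-prop-1-en-1-yl]-2,3-dihydro-1-benzofuran-2-yl]phenoxy}triisopropylsilane
Product: 9 2,3-dimethoxy-5-[(2S,3S)-7-methoxy-3-methyl-5-[(E)-prop-1-en-1-yl]-2,3-dihydro-1-benzofuran-2-yl]phenol
Conditions: TBAF (1.2 equiv), AcOH (1.2 equiv), THF, 0 °C
Reagents that add atoms: none
Why: Fluoride-induced cleavage of the aryl silyl ether (Si–F bond formation), buffered with acetic acid so that neither a free phenoxide nor a strong acid meets the benzylic ether and the propenyl group, should release the target phenol with both stereocentres untouched.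

**Compound list**
1 | 3-hydroxy-4,5-dimethoxybenzaldehyde | COc1cc(C=O)cc(O)c1OC | starting material
2 | 3,4-dimethoxy-5-[(triisopropylsilyl)oxy]benzaldehyde | COc1cc(C=O)cc(O[Si](C(C)C)(C(C)C)C(C)C)c1OC | intermediate
3 | triisopropyl{2,3-dimethoxy-5-[(E)-prop-1-en-1-yl]phenoxy}silane | C/C=C/c1cc(OC)c(OC)c(O[Si](C(C)C)(C(C)C)C(C)C)c1 | intermediate
4 | 4-bromo-2-methoxyphenol | COc1cc(Br)ccc1O | starting material
5 | 4-bromo-6,6-dimethoxycyclohexa-2,4-dien-1-one | COC1(OC)C=C(Br)C=CC1=O | intermediate
6 | (5-bromo-2-oxocyclohexa-3,5-dien-1-ylidene)(methyl)oxonium (4-bromo-2-methoxyphenoxonium ion; ion pair with the catalyst anion, not isolated) | C[O+]=C1C=C(Br)C=CC1=O | intermediate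
7 | {5-[(2S,3S)-5-bromo-7-methoxy-3-methyl-2,3-dihydro-1-benzofuran-2-yl]-2,3-dimethoxyphenoxy}triisopropylsilane | Brc1cc(OC)c2c(c1)[C@H](C)[C@@H](c1cc(O[Si](C(C)C)(C(C)C)C(C)C)c(OC)c(OC)c1)O2 | intermediate
8 | {2,3-dimethoxy-5-[(2S,3S)-7-methoxy-3-methyl-5-[(E)-prop-1-en-1-yl]-2,3-dihydro-1-benzofuran-2-yl]phenoxy}triisopropylsilane | C/C=C/c1cc(OC)c2c(c1)[C@H](C)[C@@H](c1cc(O[Si](C(C)C)(C(C)C)C(C)C)c(OC)c(OC)c1)O2 | intermediate
9 | 2,3-dimethoxy-5-[(2S,3S)-7-methoxy-3-methyl-5-[(E)-prop-1-en-1-yl]-2,3-dihydro-1-benzofuran-2-yl]phenol | C/C=C/c1cc(OC)c2c(c1)[C@H](C)[C@@H](c1cc(O)c(OC)c(OC)c1)O2 | target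

**Count**
Total steps: 6. Longest linear sequence: 5 steps (1 → 2 → 4 → 5 → 6).

**Steps most likely to fail**

1. Step 4 (Proposed new method). Ionisation of the ketal may fail to outrun conjugate addition or cycloaddition to the intact dienone. The strong acid may oligomerise the electron-rich alkene. The ion pair may discriminate the alkene faces poorly. Attack at the substituted termini may divert material.
   Fallback (known reactions only): it sets out from 3 and returns at 8. Commercial 4-(benzyloxy)-2-methoxybenzaldehyde is taken through a Dakin oxidation (mCPBA, CH2Cl2; then NaOH, MeOH) by way of 4-(benzyloxy)-2-methoxyphenyl formate F1 to 4-(benzyloxy)-2-methoxyphenol F2. Oxidative cycloaddition of F2 with 3 mediated by PhI(OCOCF3)2 (the established coupling of p-alkoxyphenols with (E)-propenylbenzenes) should give the racemic trans-5-benzyloxy dihydrobenzofuran F3. Hydrogenolysis (H2, Pd/C, EtOAc) should give the racemic dihydrobenzofuran-5-ol F4, and preparative chromatography on a chiral stationary phase the (2S,3S)-dihydrobenzofuran-5-ol F5. Triflation (Tf2O, pyridine, CH2Cl2) to the aryl triflate F6 and Suzuki–Miyaura coupling under the conditions of step 5 lead to 8.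

2. Step 3. The dienone ketal may dimerise by Diels–Alder reaction or hydrolyse to the o-quinone during isolation.
   Fallback: it sets out from 4 and returns at 7. Wessely acetoxylation (Pb(OAc)4, AcOH/CH2Cl2, rt) should give the more robust o-quinol acetate 3-bromo-1-methoxy-6-oxocyclohexa-2,4-dien-1-yl acetate F7 (racemic; its stereocentre is lost on ionisation). Under the conditions of step 4, F7 ionises by loss of acetate to the same ion 6 and so delivers 7.

3. Step 2. E-selectivity may erode in the addition/Smiles/elimination sequence, and a Z-contaminated alkene would undermine face selection in step 4.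
   Fallback: it sets out from 2 and returns at 3. Addition of EtMgBr (THF, 0 °C) gives the carbinol 1-{3,4-dimethoxy-5-[(triisopropylsilyl)oxy]phenyl}propan-1-ol F8. Acid-catalysed dehydration (cat. p-TsOH, toluene, 80 °C, dilute) passes through the benzylic cation and should give the thermodynamic E-alkene 3.

**Further compounds**
F1 | step 4 | 4-(benzyloxy)-2-methoxyphenyl formate | O=COc1ccc(OCc2ccccc2)cc1OC
F2 | step 4 | 4-(benzyloxy)-2-methoxyphenol | Oc1ccc(OCc2ccccc2)cc1OC
F3 | step 4 | racemic trans-{5-[5-(benzyloxy)-7-methoxy-3-methyl-2,3-dihydro-1-benzofuran-2-yl]-2,3-dimethoxyphenoxy}triisopropylsilane (one enantiomer drawn) | C(Oc1cc(OC)c2c(c1)[C@H](C)[C@@H](c1cc(O[Si](C(C)C)(C(C)C)C(C)C)c(OC)c(OC)c1)O2)c1ccccc1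
F4 | step 4 | racemic trans-2-{3,4-dimethoxy-5-[(triisopropylsilyl)oxy]phenyl}-7-methoxy-3-methyl-2,3-dihydro-1-benzofuran-5-ol (one enantiomer drawn) | Oc1cc(OC)c2c(c1)[C@H](C)[C@@H](c1cc(O[Si](C(C)C)(C(C)C)C(C)C)c(OC)c(OC)c1)O2
F5 | step 4 | (2S,3S)-2-{3,4-dimethoxy-5-[(triisopropylsilyl)oxy]phenyl}-7-methoxy-3-methyl-2,3-dihydro-1-benzofuran-5-ol | Oc1cc(OC)c2c(c1)[C@H](C)[C@@H](c1cc(O[Si](C(C)C)(C(C)C)C(C)C)c(OC)c(OC)c1)O2
F6 | step 4 | (2S,3S)-2-{3,4-dimethoxy-5-[(triisopropylsilyl)oxy]phenyl}-7-methoxy-3-methyl-2,3-dihydro-1-benzofuran-5-yl trifluoromethanesulfonate | O=S(=O)(Oc1cc(OC)c2c(c1)[C@H](C)[C@@H](c1cc(O[Si](C(C)C)(C(C)C)C(C)C)c(OC)c(OC)c1)O2)C(F)(F)F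
F7 | step 3 | 3-bromo-1-methoxy-6-oxocyclohexa-2,4-dien-1-yl acetate (racemic) | CC(=O)OC1(OC)C=C(Br)C=CC1=O
F8 | step 2 | 1-{3,4-dimethoxy-5-[(triisopropylsilyl)oxy]phenyl}propan-1-ol (racemic) | CCC(O)c1cc(OC)c(OC)c(O[Si](C(C)C)(C(C)C)C(C)C)c1
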